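The retrosynthesis first removes the C8 ester and the C13 methylene. It then reads the pairs H5/O6 and H7/O8, all on the α face of ring B, as two syn hydroborations of a C5=C6–C7=C8 diene, and cuts C9–C10 of that cyclohexa-1,3-diene by a retro-6π-electrocyclisation.
The enabling feature is in ring B. It has an sp3 CH2 (C9) next to the quaternary C10, and four contiguous carbons (C5–C8) that can all be sp2. Ring B is therefore the closed valence isomer of the triene C10=C5–C6=C7–C8=C9 hung on the tetrasubstituted C5=C10 alkene of ring A.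
Forward order: ring A is made by Robinson annulation (C3–C4, C5=C10). The chain is joined at C6=C7 (dibromo-olefination), C7–C11 (Negishi) and C7–C8 (Stille). Ring B is closed at C9–C10, followed by hydroboration, C13 methylenation, C15 oxidation and O8 acylation.
Stereochemistry: C1 comes from a CBS reduction, after which the trans C4 epimer is kept (C4 is also the equatorial, thermodynamic aldehyde epimer). C10 is set by torquoselection anti to the pseudoaxial C1 silyloxy group. C5, C6, C7 and C8 are set by α-face hydroboration anti to the angular methyl C14.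
Key step: step 9

Remark: eudesmane numbering is used (ring A = C1–C5, C10; ring B = C5–C10; C14 angular methyl; C15 formyl carbon; C11–C13 acrylic acid unit). The target is taken as the open hydroxy acid/hydroxy aldehyde as drawn, so acid and heat are avoided once O6 is free. TBS = tert-butyldimethylsilyl, TES = triethylsilyl, TMSE = 2-(trimethylsilyl)ethyl.

Step 1
Reactants: 1 methyl 4,4-dimethoxy-3-oxobutanoate; 2 pent-1-en-3-one
Product: 4 methyl 2-(dimethoxymethyl)-3-methyl-4-oxocyclohex-2-ene-1-carboxylate (racemic), via Michael adduct 3 (not isolated)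
Conditions: KOt-Bu (5 mol %), t-BuOH, 0 °C; then pyrrolidine, AcOH (30 mol % each), toluene, reflux, Dean–Stark
Reagents that add atoms: none
Why: Robinson annulation of the Hagemann's ester type, in which the β-keto ester carbon (C4) adds to the enone (C3) and the CH2 of the ethyl ketone (C10) then condenses with the acetal-flanked ketone (C5) in a 6-(enolendo)-exo-trig aldol, giving all of ring A with C6, C14 and C15 attached and C4 racemic.

Step 2
Reactants: 4 methyl 2-(dimethoxymethyl)-3-methyl-4-oxocyclohex-2-ene-1-carboxylate (racemic)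
Product: 5 methyl (1R,4R)-2-(dimethoxymethyl)-4-hydroxy-3-methylcyclohex-2-ene-1-carboxylate (trans)
Conditions: (S)-Me-CBS oxazaborolidine (20 mol %), BH3·SMe2 (0.7 equiv), THF, −30 °C; MeOH; chromatography
Reagents that add atoms: none
Why: In this Corey–Bakshi–Shibata reduction the catalyst distinguishes the alkenyl side (large) from the CH2 side (small) and delivers hydride to the same carbonyl face of both enantiomers of 4, so C1 becomes R throughout and the two C4 epimers become separable diastereomers, of which the trans one (1β-O, 4α-C15) is kept.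

Step 3
Reactants: 5 methyl (1R,4R)-2-(dimethoxymethyl)-4-hydroxy-3-methylcyclohex-2-ene-1-carboxylate
Product: 6 (1R,4R)-3-(dimethoxymethyl)-4-(hydroxymethyl)-2-methylcyclohex-2-en-1-ol
Conditions: LiAlH4, Et2O, 0 °C; aqueous NaOH work-up
Reagents that add atoms: none
Why: Hydride reduction of the ester is fast enough that the C4 centre should not epimerise and the alkene should not move into conjugation, while the acetal and the tetrasubstituted alkene are inert and no new stereocentre forms.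

Step 4
Reactants: 6 (1R,4R)-3-(dimethoxymethyl)-4-(hydroxymethyl)-2-methylcyclohex-2-en-1-ol
Product: 7 (1R,4R)-1-(TBSO)-4-(TBSOCH2)-3-(dimethoxymethyl)-2-methylcyclohex-2-ene
Conditions: TBSCl (2.5 equiv), imidazole, DMF, rt
Reagents that add atoms: tert-butyldimethylsilyl chloride CC(C)(C)[Si](C)(C)Cl
Why: Standard silylation of both hydroxyl groups in one operation, with no stereocentre touched.

Step 5
Reactants: 7 (1R,4R)-1-(TBSO)-4-(TBSOCH2)-3-(dimethoxymethyl)-2-methylcyclohex-2-ene
Product: 8 (3R,6R)-3-(TBSO)-6-(TBSOCH2)-2-methylcyclohex-1-ene-1-carbaldehyde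
Conditions: PPTS (10 mol %), acetone–H2O, rt
Reagents that add atoms: water O
Why: The allylic acetal ionises to a conjugated oxocarbenium ion far more easily than the silyl ethers cleave, so mild acid-catalysed hydrolysis should free only the C6 enal.

Step 6
Reactants: 8 (3R,6R)-3-(TBSO)-6-(TBSOCH2)-2-methylcyclohex-1-ene-1-carbaldehyde
Product: 9 (1R,4R)-1-(TBSO)-4-(TBSOCH2)-3-(2,2-dibromoethenyl)-2-methylcyclohex-2-ene
Conditions: CBr4, PPh3, Zn dust, CH2Cl2, 0 °C to rt
Reagents that add atoms: carbon tetrabromide BrC(Br)(Br)Br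
Why: Ramirez dibromo-olefination (the first half of the Corey–Fuchs sequence) adds C7 as a CBr2 unit, and zinc keeps the medium free of acid so the allylic silyl ether survives.

Step 7
Reactants: 10 bromoacetyl bromide; 11 2-(trimethylsilyl)ethanol
Product: 12 2-(trimethylsilyl)ethyl bromoacetate
Conditions: pyridine, CH2Cl2, 0 °C
Reagents that add atoms: none
Why: Simple acylation of the alcohol by the acid bromide supplies C11–C12 already carrying the fluoride-labile ester.

Step 8
Reactants: 9 (1R,4R)-1-(TBSO)-4-(TBSOCH2)-3-(2,2-dibromoethenyl)-2-methylcyclohex-2-ene; 12 2-(trimethylsilyl)ethyl bromoacetate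
Product: 14 2-(trimethylsilyl)ethyl (3Z)-3-bromo-4-[(3R,6R)-3-(TBSO)-6-(TBSOCH2)-2-methylcyclohex-1-en-1-yl]but-3-enoate, via zinc enolate 13 (not isolated)
Conditions: 12, Zn dust (Me3SiCl-activated), THF, 40 °C; then 9, PdCl2(DPEphos) (5 mol %), THF, rt to 45 °C
Reagents that add atoms: none
Why: In this Negishi coupling of a Reformatsky reagent with a 1,1-dibromoalkene, zerovalent palladium inserts faster into the C–Br bond trans to the bulky cyclohexenyl group, so C11 enters trans to C5 and the remaining bromine stays cis to C5 (Z).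

Step 9
Reactants: 14 2-(trimethylsilyl)ethyl (3Z)-3-bromo-4-[(3R,6R)-3-(TBSO)-6-(TBSOCH2)-2-methylcyclohex-1-en-1-yl]but-3-enoate
Product: 16 2-(trimethylsilyl)ethyl 2-[(4aR,5R,8R)-5-(TBSO)-8-(TBSOCH2)-4a-methyl-4,4a,5,6,7,8-hexahydronaphthalen-2-yl]acetate, via triene 15 (not isolated)
Conditions: Bu3SnCH=CH2 (1.5 equiv), Pd(PPh3)4 (10 mol %), BHT (cat.), degassed toluene, 100 °C
Reagents that add atoms: tributyl(vinyl)stannane C=C[Sn](CCCC)(CCCC)CCCC
Why: Stille coupling (insertion of zerovalent palladium into the C7–Br bond, transmetalation, reductive elimination with retention) places the vinyl group C8=C9 cis to C5 and so gives triene 15 (C10=C5–C6=C7–C8=C9, central double bond cis), which at the same temperature folds into its helical s-cis,s-cis form and undergoes a thermal disrotatory 6π electrocyclisation that forms the σ bond C9–C10. The closest known reaction types are domino Stille coupling–6π electrocyclisations and the thermal closure of previtamin D type and 7-cis-ionylidene type trienes, which likewise join a triene terminus to a methyl-bearing, fully substituted ring carbon. Ring B is closed in the 6π disrotatory mode by this single σ bond with no atom lost, and the C5=C6–C7=C8 diene is left in place. The only new stereocentre, C10, is controlled by ring A: allylic strain with C14 and with the dienyl chain holds the C1 silyloxy group pseudoaxial on the β face and the C4 CH2OTBS group pseudoaxial on the α face, so C9 should bind to the α face of C10 antiperiplanar to the C1–O bond (axial attack on the half-chair), and the C4 group favours the same helix because H6 then turns away from it. The step needs periselectivity against [1,7]- and [1,5]-hydrogen shifts from C14; these shifts are reversible whereas ring closure is strongly downhill, and the C11 substituent on C7 destabilises the s-trans rotamer about C7–C8 and so raises the share of the reactive fold. It also needs the cis relation of C5 and C8 at C6=C7, which is secured by the order of the two couplings on dibromide 9.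

Step 10
Reactants: 16 2-(trimethylsilyl)ethyl 2-[(4aR,5R,8R)-5-(TBSO)-8-(TBSOCH2)-4a-methyl-4,4a,5,6,7,8-hexahydronaphthalen-2-yl]acetate
Product: 18 TMSE 1β,15-bis(TBSO)-6α,8α-dihydroxy-13-nor-5αH,7αH-eudesman-12-oate, via bis-borane 17 (not isolated)
Conditions: BH3·THF (5 equiv), THF, 0 °C to rt; then 30% H2O2, 1 M NaOH, 0 °C
Reagents that add atoms: hydrogen peroxide OO; borane B (boron stays only in 17)
Why: In this hydroboration–oxidation boron goes to the CH end of each trisubstituted alkene (C6 and C8) and H–B adds syn from the α face opposite the angular C14 methyl, as with steroidal 5,7-dienes, which should set H5α, O6α, H7α and O8α (trans-decalin, all new substituents equatorial), and the oxidation proceeds with retention.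

Step 11
Reactants: 18 TMSE 1β,15-bis(TBSO)-6α,8α-dihydroxy-13-nor-5αH,7αH-eudesman-12-oate
Product: 19 TMSE 1β,15-bis(TBSO)-8α-(TESO)-6α-hydroxy-13-nor-5αH,7αH-eudesman-12-oate
Conditions: TESCl (1.05 equiv), imidazole, CH2Cl2, −20 °C
Reagents that add atoms: triethylsilyl chloride CC[Si](Cl)(CC)CC
Why: Steric differentiation in silylation should favour O8, because O8 has a CH2 neighbour (C9) whereas O6 lies between two branched carbons (C5, C7) and faces the peri C15 group.

Step 12
Reactants: 19 TMSE 1β,15-bis(TBSO)-8α-(TESO)-6α-hydroxy-13-nor-5αH,7αH-eudesman-12-oate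
Product: 20 TMSE 1β,6α,15-tris(TBSO)-8α-(TESO)-13-nor-5αH,7αH-eudesman-12-oate
Conditions: TBSOTf, 2,6-lutidine, CH2Cl2, 0 °C
Reagents that add atoms: tert-butyldimethylsilyl triflate CC(C)(C)[Si](C)(C)OS(=O)(=O)C(F)(F)F
Why: The silyl triflate silylates the hindered equatorial O6, which must be blocked before enolate chemistry at C11 so that it cannot close onto C12.

Step 13
Reactants: 20 TMSE 1β,6α,15-tris(TBSO)-8α-(TESO)-13-nor-5αH,7αH-eudesman-12-oate
Product: 23 TMSE 1β,6α,15-tris(TBSO)-8α-(TESO)-eudesm-11(13)-en-12-oate, via Mannich base 21 (not isolated), via ammonium iodide 22 (not isolated)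
Conditions: LiN(i-Pr)2 (LDA), THF, −78 °C; Me2N=CH2+ I−, −78 °C to rt; MeI, CH2Cl2, rt; DBU, rt
Reagents that add atoms: Eschenmoser's salt C=[N+](C)C.[I-]; iodomethane CI (its carbon stays only in 22)
Why: α-Methylenation proceeds by Mannich reaction of the ester enolate with Eschenmoser's salt, quaternisation and E1cB loss of trimethylamine, the oxygens at C6 and C8 being γ to the enolate and so unable to eliminate, and the transient C11 stereocentre is erased.

Step 14
Reactants: 23 TMSE 1β,6α,15-tris(TBSO)-8α-(TESO)-eudesm-11(13)-en-12-oate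
Product: 24 TMSE 1β,6α-bis(TBSO)-8α,15-dihydroxyeudesm-11(13)-en-12-oate
Conditions: HF·pyridine, pyridine, THF, 0 °C
Reagents that add atoms: none
Why: The lability order (primary TBS and secondary TES before hindered secondary TBS) should let buffered HF·pyridine free O15 and O8, while O1 (next to the quaternary C10) and O6 (peri-hindered) stay silylated.

Step 15
Reactants: 24 TMSE 1β,6α-bis(TBSO)-8α,15-dihydroxyeudesm-11(13)-en-12-oate
Product: 25 TMSE 1β,6α-bis(TBSO)-8α-hydroxy-15-oxoeudesm-11(13)-en-12-oate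
Conditions: TEMPO (10 mol %), PhI(OAc)2, CH2Cl2, rt
Reagents that add atoms: none
Why: Oxoammonium (TEMPO) oxidation is selective for the primary alcohol over the hindered secondary O8–H, and the formyl group is already the equatorial 4α (thermodynamic) epimer, so C4 cannot drift.

Step 16
Reactants: 26 methyl 2-(hydroxymethyl)acrylate
Product: 27 methyl 2-[(TBSO)methyl]acrylate
Conditions: TBSCl, imidazole, CH2Cl2, rt
Reagents that add atoms: tert-butyldimethylsilyl chloride CC(C)(C)[Si](C)(C)Cl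
Why: Standard silylation of the primary allylic alcohol.

Step 17
Reactants: 27 methyl 2-[(TBSO)methyl]acrylate
Product: 28 2-[(TBSO)methyl]acrylic acid
Conditions: LiOH, THF–H2O, 0 °C; 1 M HCl to pH 4
Reagents that add atoms: lithium hydroxide [Li+].[OH-]
Why: Saponification of the methyl ester, to which the TBS ether is stable.

Step 18
Reactants: 25 TMSE 1β,6α-bis(TBSO)-8α-hydroxy-15-oxoeudesm-11(13)-en-12-oate; 28 2-[(TBSO)methyl]acrylic acid
Product: 29 TMSE 1β,6α-bis(TBSO)-8α-{2-[(TBSO)methyl]acryloyloxy}-15-oxoeudesm-11(13)-en-12-oate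
Conditions: EDC·HCl, DMAP, CH2Cl2, 0 °C to rt
Reagents that add atoms: none
Why: Steglich esterification of the only free hydroxyl group (equatorial O8), in which the C8–O bond is not broken, so the configuration is retained.

Step 19
Reactants: 29 TMSE 1β,6α-bis(TBSO)-8α-{2-[(TBSO)methyl]acryloyloxy}-15-oxoeudesm-11(13)-en-12-oate
Product: 30 TMSE 1β,6α-dihydroxy-8α-[2-(hydroxymethyl)acryloyloxy]-15-oxoeudesm-11(13)-en-12-oate
Conditions: HF·pyridine, THF, 0 °C to rt
Reagents that add atoms: none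
Why: HF·pyridine removes the three TBS ethers but leaves the TMSE ester, both acrylates and the aldehyde, and keeping C12 esterified at this acidic stage disfavours closure of O6 onto C12.

Step 20
Reactants: 30 TMSE 1β,6α-dihydroxy-8α-[2-(hydroxymethyl)acryloyloxy]-15-oxoeudesm-11(13)-en-12-oate
Product: 31 1β,6α-dihydroxy-8α-[2-(hydroxymethyl)acryloyloxy]-15-oxoeudesm-11(13)-en-12-oic acid (CNP0599450.1)
Conditions: TASF, DMF, 0 °C; then AcOH (1 equiv), cold extractive work-up
Reagents that add atoms: none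
Why: Fluoride attack at silicon triggers β-elimination of the TMSE group and frees the carboxylate under non-acidic conditions, and neutralisation with one equivalent of acetic acid should give the open hydroxy acid with all seven stereocentres untouched.

Compound list
1 | methyl 4,4-dimethoxy-3-oxobutanoate | COC(OC)C(=O)CC(=O)OC | starting material
2 | pent-1-en-3-one | C=CC(=O)CC | starting material
3 | methyl 2-(2,2-dimethoxyacetyl)-5-oxoheptanoate (racemic) | COC(OC)C(=O)C(CCC(=O)CC)C(=O)OC | intermediate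
4 | methyl 2-(dimethoxymethyl)-3-methyl-4-oxocyclohex-2-ene-1-carboxylate (racemic) | COC(OC)C1=C(C)C(=O)CCC1C(=O)OC | intermediate
5 | methyl (1R,4R)-2-(dimethoxymethyl)-4-hydroxy-3-methylcyclohex-2-ene-1-carboxylate | COC(OC)C1=C(C)[C@H](O)CC[C@H]1C(=O)OC | intermediate
6 | (1R,4R)-3-(dimethoxymethyl)-4-(hydroxymethyl)-2-methylcyclohex-2-en-1-ol | COC(OC)C1=C(C)[C@H](O)CC[C@H]1CO | intermediate
7 | (1R,4R)-1-(TBSO)-4-(TBSOCH2)-3-(dimethoxymethyl)-2-methylcyclohex-2-ene | COC(OC)C1=C(C)[C@H](O[Si](C)(C)C(C)(C)C)CC[C@H]1CO[Si](C)(C)C(C)(C)C | intermediate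
8 | (3R,6R)-3-(TBSO)-6-(TBSOCH2)-2-methylcyclohex-1-ene-1-carbaldehyde | O=CC1=C(C)[C@H](O[Si](C)(C)C(C)(C)C)CC[C@H]1CO[Si](C)(C)C(C)(C)C | intermediate
9 | (1R,4R)-1-(TBSO)-4-(TBSOCH2)-3-(2,2-dibromoethenyl)-2-methylcyclohex-2-ene | BrC(Br)=CC1=C(C)[C@H](O[Si](C)(C)C(C)(C)C)CC[C@H]1CO[Si](C)(C)C(C)(C)C | intermediate
10 | bromoacetyl bromide | BrCC(=O)Br | starting material
11 | 2-(trimethylsilyl)ethanol | OCC[Si](C)(C)C | starting material
12 | 2-(trimethylsilyl)ethyl bromoacetate | BrCC(=O)OCC[Si](C)(C)C | intermediate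
13 | bromo{2-oxo-2-[2-(trimethylsilyl)ethoxy]ethyl}zinc (Reformatsky reagent) | Br[Zn]CC(=O)OCC[Si](C)(C)C | intermediate
14 | 2-(trimethylsilyl)ethyl (3Z)-3-bromo-4-[(3R,6R)-3-(TBSO)-6-(TBSOCH2)-2-methylcyclohex-1-en-1-yl]but-3-enoate | Br/C(CC(=O)OCC[Si](C)(C)C)=C\C1=C(C)[C@H](O[Si](C)(C)C(C)(C)C)CC[C@H]1CO[Si](C)(C)C(C)(C)C | intermediate
15 | 2-(trimethylsilyl)ethyl (3Z)-3-{[(3R,6R)-3-(TBSO)-6-(TBSOCH2)-2-methylcyclohex-1-en-1-yl]methylidene}pent-4-enoate | C=C/C(CC(=O)OCC[Si](C)(C)C)=C\C1=C(C)[C@H](O[Si](C)(C)C(C)(C)C)CC[C@H]1CO[Si](C)(C)C(C)(C)C | intermediate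
16 | 2-(trimethylsilyl)ethyl 2-[(4aR,5R,8R)-5-(TBSO)-8-(TBSOCH2)-4a-methyl-4,4a,5,6,7,8-hexahydronaphthalen-2-yl]acetate | C1=C(CC(=O)OCC[Si](C)(C)C)C=C2[C@H](CO[Si](C)(C)C(C)(C)C)CC[C@@H](O[Si](C)(C)C(C)(C)C)[C@]2(C)C1 | intermediate
17 | TMSE 1β,15-bis(TBSO)-6α,8α-diboranyl-13-nor-5αH,7αH-eudesman-12-oate | B[C@H]1C[C@]2(C)[C@@H]([C@@H](B)[C@@H]1CC(=O)OCC[Si](C)(C)C)[C@H](CO[Si](C)(C)C(C)(C)C)CC[C@H]2O[Si](C)(C)C(C)(C)C | intermediate
18 | TMSE 1β,15-bis(TBSO)-6α,8α-dihydroxy-13-nor-5αH,7αH-eudesman-12-oate | O[C@H]1C[C@]2(C)[C@@H]([C@@H](O)[C@@H]1CC(=O)OCC[Si](C)(C)C)[C@H](CO[Si](C)(C)C(C)(C)C)CC[C@H]2O[Si](C)(C)C(C)(C)C | intermediate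
19 | TMSE 1β,15-bis(TBSO)-8α-(TESO)-6α-hydroxy-13-nor-5αH,7αH-eudesman-12-oate | CC[Si](CC)(CC)O[C@H]1C[C@]2(C)[C@@H]([C@@H](O)[C@@H]1CC(=O)OCC[Si](C)(C)C)[C@H](CO[Si](C)(C)C(C)(C)C)CC[C@H]2O[Si](C)(C)C(C)(C)C | intermediate
20 | TMSE 1β,6α,15-tris(TBSO)-8α-(TESO)-13-nor-5αH,7αH-eudesman-12-oate | CC[Si](CC)(CC)O[C@H]1C[C@]2(C)[C@@H]([C@@H](O[Si](C)(C)C(C)(C)C)[C@@H]1CC(=O)OCC[Si](C)(C)C)[C@H](CO[Si](C)(C)C(C)(C)C)CC[C@H]2O[Si](C)(C)C(C)(C)C | intermediate
21 | TMSE 1β,6α,15-tris(TBSO)-8α-(TESO)-13-(dimethylamino)eudesman-12-oate (C11 epimers) | CC[Si](CC)(CC)O[C@H]1C[C@]2(C)[C@@H]([C@@H](O[Si](C)(C)C(C)(C)C)[C@@H]1C(CN(C)C)C(=O)OCC[Si](C)(C)C)[C@H](CO[Si](C)(C)C(C)(C)C)CC[C@H]2O[Si](C)(C)C(C)(C)C | intermediate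
22 | the 13-trimethylammonium iodide of 21 (C11 epimers) | CC[Si](CC)(CC)O[C@H]1C[C@]2(C)[C@@H]([C@@H](O[Si](C)(C)C(C)(C)C)[C@@H]1C(C[N+](C)(C)C)C(=O)OCC[Si](C)(C)C)[C@H](CO[Si](C)(C)C(C)(C)C)CC[C@H]2O[Si](C)(C)C(C)(C)C.[I-] | intermediate
23 | TMSE 1β,6α,15-tris(TBSO)-8α-(TESO)-eudesm-11(13)-en-12-oate | CC[Si](CC)(CC)O[C@H]1C[C@]2(C)[C@@H]([C@@H](O[Si](C)(C)C(C)(C)C)[C@@H]1C(=C)C(=O)OCC[Si](C)(C)C)[C@H](CO[Si](C)(C)C(C)(C)C)CC[C@H]2O[Si](C)(C)C(C)(C)C | intermediate
24 | TMSE 1β,6α-bis(TBSO)-8α,15-dihydroxyeudesm-11(13)-en-12-oate | O[C@H]1C[C@]2(C)[C@@H]([C@@H](O[Si](C)(C)C(C)(C)C)[C@@H]1C(=C)C(=O)OCC[Si](C)(C)C)[C@H](CO)CC[C@H]2O[Si](C)(C)C(C)(C)C | intermediate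
25 | TMSE 1β,6α-bis(TBSO)-8α-hydroxy-15-oxoeudesm-11(13)-en-12-oate | O[C@H]1C[C@]2(C)[C@@H]([C@@H](O[Si](C)(C)C(C)(C)C)[C@@H]1C(=C)C(=O)OCC[Si](C)(C)C)[C@H](C=O)CC[C@H]2O[Si](C)(C)C(C)(C)C | intermediate
26 | methyl 2-(hydroxymethyl)acrylate | C=C(CO)C(=O)OC | starting material
27 | methyl 2-[(TBSO)methyl]acrylate | C=C(CO[Si](C)(C)C(C)(C)C)C(=O)OC | intermediate
28 | 2-[(TBSO)methyl]acrylic acid | C=C(CO[Si](C)(C)C(C)(C)C)C(=O)O | intermediate
29 | TMSE 1β,6α-bis(TBSO)-8α-{2-[(TBSO)methyl]acryloyloxy}-15-oxoeudesm-11(13)-en-12-oate | C=C(CO[Si](C)(C)C(C)(C)C)C(=O)O[C@H]1C[C@]2(C)[C@@H]([C@@H](O[Si](C)(C)C(C)(C)C)[C@@H]1C(=C)C(=O)OCC[Si](C)(C)C)[C@H](C=O)CC[C@H]2O[Si](C)(C)C(C)(C)C | intermediate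
30 | TMSE 1β,6α-dihydroxy-8α-[2-(hydroxymethyl)acryloyloxy]-15-oxoeudesm-11(13)-en-12-oate | C=C(CO)C(=O)O[C@H]1C[C@]2(C)[C@@H]([C@@H](O)[C@@H]1C(=C)C(=O)OCC[Si](C)(C)C)[C@H](C=O)CC[C@H]2O | intermediate
31 | 1β,6α-dihydroxy-8α-[2-(hydroxymethyl)acryloyloxy]-15-oxoeudesm-11(13)-en-12-oic acid (CNP0599450.1) | C=C(CO)C(=O)O[C@H]1C[C@]2(C)[C@@H]([C@@H](O)[C@@H]1C(=C)C(=O)O)[C@H](C=O)CC[C@H]2O | target

Total step count: 20. Longest linear sequence: 17 steps (1–6, 8–15, 18–20).

Steps most likely to fail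

Step 9. At the temperature that the hindered coupling needs, hydrogen shifts from the C14 methyl group ([1,7] to C9, [1,5] to C7) may drain the triene faster than it closes. The two helical folds may also lie too close in energy, which would erode facial selectivity at C10. The fallback separates the two events and leaves the thermal surface. Bromide 14 is coupled at room temperature with CH2=CHZnBr and Pd(P(t-Bu)3)2 in THF, and triene 15 is isolated cold. It is then closed photochemically (λ ≥ 300 nm, pentane, −20 °C) in the conrotatory excited-state mode, the manifold in which previtamin D type trienes re-form their 9,10-bond. Because C9 is a CH2 group, both rotation senses give the same constitution, and the same ring A bias decides C10, while the thermal hydrogen shifts are frozen out. The fallback sets out from 14 and comes back at 16 (new compounds: none F0).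

Step 10. Hydroborating two conjugated double bonds in one operation may suffer from imperfect site and face selectivity (allylborane formation and 1,3-boron shift). Excess borane may slowly reduce the ester, and the new alkoxides may close onto C12 during the basic oxidation. The fallback functionalises one alkene at a time, with protection in between.
- Diene 16 is treated with 9-BBN (THF, 40 °C; NaBO3·4H2O work-up). Only the less hindered C7=C8 bond should react, giving TMSE 1β,15-bis(TBSO)-8α-hydroxy-13-nor-7αH-eudesm-5-en-12-oate F1.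
- TESCl and imidazole convert it into the 8-O-triethylsilyl ether F2.
- A cholesterol-type hydroboration of the remaining C5=C6 bond (BH3·SMe2; NaBO3·4H2O) gives 19 directly, so the selective silylation of step 11 is no longer needed.

The fallback sets out from 16 and comes back at 19.

Step 8. The zinc enolate may couple sluggishly, discrimination between the two C–Br bonds may be lost, or dehydrobromination to a bromoalkyne may intervene. The fallback sets the alkene geometry by olefination instead of site-selective coupling and brings in C12 by carbonylation.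
- Enal 8 reacts with Ph3P=C(Br)CO2Me (CH2Cl2, rt, Wittig reaction, ester trans to C5) to give methyl (2Z)-2-bromo-3-[(3R,6R)-3-(TBSO)-6-(TBSOCH2)-2-methylcyclohex-1-en-1-yl]prop-2-enoate F3.
- Stille coupling with Bu3SnCH=CH2 and Pd(PPh3)4 in toluene at 100 °C gives the triene ester methyl (2E)-2-ethenyl-3-[(3R,6R)-3-(TBSO)-6-(TBSOCH2)-2-methylcyclohex-1-en-1-yl]prop-2-enoate F4.
- F4 closes in the same pot to methyl (4aR,5R,8R)-5-(TBSO)-8-(TBSOCH2)-4a-methyl-4,4a,5,6,7,8-hexahydronaphthalene-2-carboxylate F5.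
- i-Bu2AlH (CH2Cl2, −78 °C) gives the dienylic alcohol [(4aR,5R,8R)-5-(TBSO)-8-(TBSOCH2)-4a-methyl-4,4a,5,6,7,8-hexahydronaphthalen-2-yl]methanol F6.
- 2-(Trimethylsilyl)ethyl chloroformate and pyridine give the mixed carbonate [(4aR,5R,8R)-5-(TBSO)-8-(TBSOCH2)-4a-methyl-4,4a,5,6,7,8-hexahydronaphthalen-2-yl]methyl 2-(trimethylsilyl)ethyl carbonate F7.
- Decarboxylative allylic carbonylation (Pd(OAc)2, PPh3, CO 30 atm, toluene, 50 °C; CO enters at the primary allyl terminus C11) gives 16.

The fallback sets out from 8 and comes back at 16.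

Further compounds
F0 | step 9 | none | none
F1 | step 10 | TMSE 1β,15-bis(TBSO)-8α-hydroxy-13-nor-7αH-eudesm-5-en-12-oate | O[C@H]1C[C@]2(C)C(=C[C@@H]1CC(=O)OCC[Si](C)(C)C)[C@H](CO[Si](C)(C)C(C)(C)C)CC[C@H]2O[Si](C)(C)C(C)(C)C
F2 | step 10 | TMSE 1β,15-bis(TBSO)-8α-(TESO)-13-nor-7αH-eudesm-5-en-12-oate | CC[Si](CC)(CC)O[C@H]1C[C@]2(C)C(=C[C@@H]1CC(=O)OCC[Si](C)(C)C)[C@H](CO[Si](C)(C)C(C)(C)C)CC[C@H]2O[Si](C)(C)C(C)(C)C
F3 | step 8 | methyl (2Z)-2-bromo-3-[(3R,6R)-3-(TBSO)-6-(TBSOCH2)-2-methylcyclohex-1-en-1-yl]prop-2-enoate | Br/C(C(=O)OC)=C\C1=C(C)[C@H](O[Si](C)(C)C(C)(C)C)CC[C@H]1CO[Si](C)(C)C(C)(C)C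
F4 | step 8 | methyl (2E)-2-ethenyl-3-[(3R,6R)-3-(TBSO)-6-(TBSOCH2)-2-methylcyclohex-1-en-1-yl]prop-2-enoate | C=C/C(C(=O)OC)=C\C1=C(C)[C@H](O[Si](C)(C)C(C)(C)C)CC[C@H]1CO[Si](C)(C)C(C)(C)C
F5 | step 8 | methyl (4aR,5R,8R)-5-(TBSO)-8-(TBSOCH2)-4a-methyl-4,4a,5,6,7,8-hexahydronaphthalene-2-carboxylate | C1=C(C(=O)OC)C=C2[C@H](CO[Si](C)(C)C(C)(C)C)CC[C@@H](O[Si](C)(C)C(C)(C)C)[C@]2(C)C1
F6 | step 8 | [(4aR,5R,8R)-5-(TBSO)-8-(TBSOCH2)-4a-methyl-4,4a,5,6,7,8-hexahydronaphthalen-2-yl]methanol | C1=C(CO)C=C2[C@H](CO[Si](C)(C)C(C)(C)C)CC[C@@H](O[Si](C)(C)C(C)(C)C)[C@]2(C)C1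
F7 | step 8 | [(4aR,5R,8R)-5-(TBSO)-8-(TBSOCH2)-4a-methyl-4,4a,5,6,7,8-hexahydronaphthalen-2-yl]methyl 2-(trimethylsilyl)ethyl carbonate | C1=C(COC(=O)OCC[Si](C)(C)C)C=C2[C@H](CO[Si](C)(C)C(C)(C)C)CC[C@@H](O[Si](C)(C)C(C)(C)C)[C@]2(C)C1
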